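**Retrosynthetic overview**
1. Feature: in the oxolane (O1, C2 aryl, C3 CH2OH, C4 aroyl, C5) both aryl rings are 3-hydroxy-4-methoxyphenyl. Only the ring on C2 is free of the carbonyl and has its 4-methoxy group para to the sp3 carbon C2, so it is the easier ring to oxidise and C2 can carry a cation.
2. Key disconnection O1–C2: anodic oxidation of the benzylic CH2 of seco keto alcohol 17 and capture of the C2 cation by the hydroxyl on C5.
3. 17 comes from ketone 14 and formaldehyde (C5). 14 comes from (R)-lactone 8 (C2, C3, C4 and the CH2O on C3) and aryllithium 11 (aroyl group).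
4. 8 comes from isovanillin and dimethyl succinate by Stobbe condensation, asymmetric hydrogenation (sets C3) and ester reduction. The lactone ring is made in step 4 and opened in step 6; the oxolane is the only ring formed and kept (step 10).
5. C2 is set by C3 in the ring closure and C4 afterwards by base equilibration. Fluoride and hydrogenolysis then free the three hydroxyl groups.

Key step: step 10

Assumption: the (4S,5S) antipode of MOD-DIOP, (4S,5S)-4,5-bis{[bis(4-methoxy-3,5-dimethylphenyl)phosphino]methyl}-2,2-dimethyl-1,3-dioxolane, is taken to deliver the R half-ester 6 from the E alkene 5. If lactone 8 proves to belong to the S series, the (4R,5R) ligand is used in step 3 and nothing else changes.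

Step 1
Reactants: 1 isovanillin (3-hydroxy-4-methoxybenzaldehyde)
Product: 2 3-(benzyloxy)-4-methoxybenzaldehyde
Conditions: BnBr, K2CO3, DMF, 60 °C
Reagents that add atoms: benzyl bromide, BrCc1ccccc1
Why: Williamson ether synthesis on the phenoxide; the benzyl ether withstands the methoxide, hydride and aryllithium steps ahead.

Step 2
Reactants: 2 3-(benzyloxy)-4-methoxybenzaldehyde; 3 dimethyl succinate
Product: 5 (E)-4-[3-(benzyloxy)-4-methoxyphenyl]-3-(methoxycarbonyl)but-3-enoic acid, via paraconate lactone 4 (not isolated)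
Conditions: NaOMe, MeOH, reflux; then aq. HCl
Reagents that add atoms: none
Why: Stobbe condensation: the succinate enolate adds to the aldehyde, the aldolate lactonises to 4 and base-induced opening of the lactone gives the half-ester carboxylate, with the aryl group trans to the ester (E) for steric reasons.

Step 3
Reactants: 5 (E)-4-[3-(benzyloxy)-4-methoxyphenyl]-3-(methoxycarbonyl)but-3-enoic acid
Product: 6 (3R)-4-[3-(benzyloxy)-4-methoxyphenyl]-3-(methoxycarbonyl)butanoic acid
Conditions: H2 (1 atm), [Rh(cod)Cl]2 (0.5 mol%), (4S,5S)-MOD-DIOP (1.1 mol%), Et3N (1 equiv), MeOH, 30 °C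
Reagents that add atoms: none
Why: Asymmetric hydrogenation of an itaconate-type half-ester with a rhodium bisphosphine catalyst: carboxylate and alkene bind the metal together and the ligand picks the alkene face, which sets the centre that becomes C3 of the target, while the homogeneous catalyst does not cleave the benzyl ether.

Step 4
Reactants: 6 (3R)-4-[3-(benzyloxy)-4-methoxyphenyl]-3-(methoxycarbonyl)butanoic acid
Product: 8 (4R)-4-[3-(benzyloxy)-4-methoxybenzyl]oxolan-2-one, via hydroxy acid 7 (not isolated)
Conditions: KOH (1 equiv), EtOH, 0 °C; Ca(BH4)2 (from CaCl2 and NaBH4), EtOH, −10 °C to rt; then 3 M HCl, rt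
Reagents that add atoms: none
Why: Chemoselective ester reduction followed by lactonisation: the potassium carboxylate resists Ca(BH4)2 while the methyl ester is reduced to CH2OH, and acid closes hydroxy acid 7 to the five-membered lactone without touching the stereocentre.

Step 5
Reactants: 9 5-bromo-2-methoxyphenol
Product: 10 2-(benzyloxy)-4-bromo-1-methoxybenzene
Conditions: BnBr, K2CO3, DMF, 60 °C
Reagents that add atoms: benzyl bromide, BrCc1ccccc1
Why: Williamson ether synthesis; the phenol must be masked before the bromine–lithium exchange.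

Step 6
Reactants: 10 2-(benzyloxy)-4-bromo-1-methoxybenzene; 8 (4R)-4-[3-(benzyloxy)-4-methoxybenzyl]oxolan-2-one
Product: 13 (3R)-1,4-bis[3-(benzyloxy)-4-methoxyphenyl]-3-(hydroxymethyl)butan-1-one, via aryllithium 11 (not isolated), via lithium lactolate 12 (not isolated)
Conditions: 10, n-BuLi, THF, −78 °C; then added to 8, THF, −78 °C; sat. aq. NH4Cl, −78 °C to rt
Reagents that add atoms: none
Why: Bromine–lithium exchange and single addition of aryllithium 11 to the lactone carbonyl: lactolate 12 stays tetrahedral at −78 °C and so blocks a second addition, and on protonation the γ-hydroxy ketone is favoured over the lactol because the ketone is conjugated to the aryl ring.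

Step 7
Reactants: 13 (3R)-1,4-bis[3-(benzyloxy)-4-methoxyphenyl]-3-(hydroxymethyl)butan-1-one
Product: 14 (3R)-1,4-bis[3-(benzyloxy)-4-methoxyphenyl]-3-{[(tert-butyldiphenylsilyl)oxy]methyl}butan-1-one
Conditions: TBDPSCl, imidazole, DMF, 0 °C to rt
Reagents that add atoms: tert-butyl(chloro)diphenylsilane, CC(C)(C)[Si](Cl)(c1ccccc1)c1ccccc1
Why: Silylation of the primary alcohol with imidazole, a base too weak to enolise the ketone; the robust silyl ether survives steps 8 to 11 and later leaves with fluoride, so that the last hydrogenolysis has only two aryl benzyl ethers to cleave.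

Step 8
Reactants: 14 (3R)-1,4-bis[3-(benzyloxy)-4-methoxyphenyl]-3-{[(tert-butyldiphenylsilyl)oxy]methyl}butan-1-one
Product: 15 (1Z,3R)-1,4-bis[3-(benzyloxy)-4-methoxyphenyl]-3-{[(tert-butyldiphenylsilyl)oxy]methyl}-1-[(trimethylsilyl)oxy]but-1-ene
Conditions: TMSOTf, Et3N, CH2Cl2, 0 °C
Reagents that add atoms: trimethylsilyl triflate, C[Si](C)(C)OS(=O)(=O)C(F)(F)F
Why: Soft enolisation of the aryl ketone (silyl enol ether formation) at its only enolisable position, giving the more stable Z isomer; the ethers and the C3 centre are untouched.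

Step 9
Reactants: 15 (1Z,3R)-1,4-bis[3-(benzyloxy)-4-methoxyphenyl]-3-{[(tert-butyldiphenylsilyl)oxy]methyl}-1-[(trimethylsilyl)oxy]but-1-ene; 16 formaldehyde (37% aqueous solution)
Product: 17 (2RS,3R)-1,4-bis[3-(benzyloxy)-4-methoxyphenyl]-3-{[(tert-butyldiphenylsilyl)oxy]methyl}-2-(hydroxymethyl)butan-1-one, the seco keto alcohol, as both C2 epimers
Conditions: 37% aq. HCHO, Yb(OTf)3 (10 mol%), THF, rt
Reagents that add atoms: none
Why: Mukaiyama aldol addition to aqueous formaldehyde under water-tolerant Lewis acid catalysis, which avoids the basic conditions under which the β-hydroxy ketone would dehydrate or cleave by retro-aldol reaction; the new centre (C4 of the target) forms without useful control because the neighbouring centre carries two similar CH2X groups, and both epimers are carried on since this centre is corrected in step 11.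

Step 10
Reactants: 17 (2RS,3R)-1,4-bis[3-(benzyloxy)-4-methoxyphenyl]-3-{[(tert-butyldiphenylsilyl)oxy]methyl}-2-(hydroxymethyl)butan-1-one
Product: 18 (2S,3R,4RS)-4-[3-(benzyloxy)-4-methoxybenzoyl]-2-[3-(benzyloxy)-4-methoxyphenyl]-3-{[(tert-butyldiphenylsilyl)oxy]methyl}oxolane, as both C4 epimers
Conditions: undivided cell, graphite anode, Pt cathode, controlled potential at the first anodic wave (located by cyclic voltammetry), 2.0–2.2 F/mol, n-Bu4NPF6 (0.1 M), 2,6-lutidine (2 equiv), CH2Cl2/HFIP 4:1, 0 °C
Reagents that add atoms: none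
Why: The anode takes one electron from the alkyl-substituted 3-benzyloxy-4-methoxyphenyl ring, 2,6-lutidine removes a proton from its benzylic CH2 and the resulting radical gives up a second electron, so that C2 becomes a cation delocalised onto the para methoxy oxygen as a quinone-methide-like oxocarbenium ion; at the platinum cathode the two protons are reduced to H2 well before the aryl ketone could be. The closest known reaction type is the anodic benzylic C–H oxidation of 4-alkylanisoles with capture by alcohols, with the quinone-mediated oxidative cycloetherification of aryl-substituted alcohols as its chemical counterpart. The oxolane is closed in a 5-exo-trig mode: the hydroxyl oxygen on C5 adds to the planar C2, whose double bond to the arene lies outside the new ring, and this forms O1–C2. The C2 centre is controlled by the R centre at C3, because in the envelope transition state the aryl group sits pseudo-equatorial and the new C–O bond forms anti to the silyloxymethyl group, giving 2,3-trans in either C4 epimer. The step needs site selectivity between the two dialkoxyarenes and between substrate and product: the carbonyl on the aroyl ring and, in the product, the ether oxygen on C2 raise the oxidation potential, and the charge is held at about 2 F/mol at the first wave so that the product C2–H is not oxidised further. It also needs chemoselectivity among oxygen nucleophiles, which the substrate secures because the silyl ether oxygen could only close an oxetane and HFIP is too poor a nucleophile to intercept the cation.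

Step 11
Reactants: 18 (2S,3R,4RS)-4-[3-(benzyloxy)-4-methoxybenzoyl]-2-[3-(benzyloxy)-4-methoxyphenyl]-3-{[(tert-butyldiphenylsilyl)oxy]methyl}oxolane
Product: 19 (2S,3R,4S)-4-[3-(benzyloxy)-4-methoxybenzoyl]-2-[3-(benzyloxy)-4-methoxyphenyl]-3-{[(tert-butyldiphenylsilyl)oxy]methyl}oxolane
Conditions: K2CO3, MeOH/THF 1:1, rt
Reagents that add atoms: none
Why: Base-mediated epimerisation through the ketone enolate: C4 is the only acidic centre, and reprotonation under thermodynamic control should place the aroyl group trans to the C3 substituent (all-trans, 2,4-cis), while ring opening by β-elimination of O1 is the reverse of a 5-endo-trig closure and is stereoelectronically disfavoured.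

Step 12
Reactants: 19 (2S,3R,4S)-4-[3-(benzyloxy)-4-methoxybenzoyl]-2-[3-(benzyloxy)-4-methoxyphenyl]-3-{[(tert-butyldiphenylsilyl)oxy]methyl}oxolane
Product: 20 (2S,3R,4S)-4-[3-(benzyloxy)-4-methoxybenzoyl]-2-[3-(benzyloxy)-4-methoxyphenyl]-3-(hydroxymethyl)oxolane
Conditions: Bu4NF, AcOH (1:1), THF, 0 °C to rt
Reagents that add atoms: none
Why: Fluoride-induced cleavage of the silyl ether; acetic acid buffers the alkoxide so that the C4 centre set in step 11 is not disturbed.

Step 13
Reactants: 20 (2S,3R,4S)-4-[3-(benzyloxy)-4-methoxybenzoyl]-2-[3-(benzyloxy)-4-methoxyphenyl]-3-(hydroxymethyl)oxolane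
Product: 21 (2S,3R,4S)-4-(3-hydroxy-4-methoxybenzoyl)-2-(3-hydroxy-4-methoxyphenyl)-3-(hydroxymethyl)oxolane (CNP0234761.1)
Conditions: H2 (1 atm), Pd/C (10 wt% Pd), EtOAc, rt
Reagents that add atoms: none
Why: Hydrogenolysis of the two aryl benzyl ethers, which in ethyl acetate at 1 atm should be much faster than cleavage of the hindered cyclic benzylic O1–C2 bond or reduction of the electron-rich aryl ketone; the reaction is stopped as soon as debenzylation is complete.

**Compound list**
1 | isovanillin | COc1ccc(C=O)cc1O | starting material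
2 | 3-(benzyloxy)-4-methoxybenzaldehyde | COc1ccc(C=O)cc1OCc1ccccc1 | intermediate
3 | dimethyl succinate | COC(=O)CCC(=O)OC | starting material
4 | methyl 2-[3-(benzyloxy)-4-methoxyphenyl]-5-oxooxolane-3-carboxylate (paraconate lactone, stereoisomer mixture) | COC(=O)C1CC(=O)OC1c1ccc(OC)c(OCc2ccccc2)c1 | intermediate (not isolated)
5 | (E)-4-[3-(benzyloxy)-4-methoxyphenyl]-3-(methoxycarbonyl)but-3-enoic acid | COC(=O)/C(CC(=O)O)=C/c1ccc(OC)c(OCc2ccccc2)c1 | intermediate
6 | (3R)-4-[3-(benzyloxy)-4-methoxyphenyl]-3-(methoxycarbonyl)butanoic acid | COC(=O)[C@@H](CC(=O)O)Cc1ccc(OC)c(OCc2ccccc2)c1 | intermediate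
7 | (3R)-4-[3-(benzyloxy)-4-methoxyphenyl]-3-(hydroxymethyl)butanoic acid | OC[C@@H](CC(=O)O)Cc1ccc(OC)c(OCc2ccccc2)c1 | intermediate (not isolated)
8 | (4R)-4-[3-(benzyloxy)-4-methoxybenzyl]oxolan-2-one | O=C1C[C@@H](Cc2ccc(OC)c(OCc3ccccc3)c2)CO1 | intermediate
9 | 5-bromo-2-methoxyphenol | COc1ccc(Br)cc1O | starting material
10 | 2-(benzyloxy)-4-bromo-1-methoxybenzene | COc1ccc(Br)cc1OCc1ccccc1 | intermediate
11 | [3-(benzyloxy)-4-methoxyphenyl]lithium | [Li]c1ccc(OC)c(OCc2ccccc2)c1 | intermediate (not isolated)
12 | lithium (4R)-2-[3-(benzyloxy)-4-methoxyphenyl]-4-[3-(benzyloxy)-4-methoxybenzyl]oxolan-2-olate (both configurations at C2) | [Li]OC1(c2ccc(OC)c(OCc3ccccc3)c2)C[C@@H](Cc2ccc(OC)c(OCc3ccccc3)c2)CO1 | intermediate (not isolated)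
13 | (3R)-1,4-bis[3-(benzyloxy)-4-methoxyphenyl]-3-(hydroxymethyl)butan-1-one | COc1ccc(C(=O)C[C@@H](Cc2ccc(OC)c(OCc3ccccc3)c2)CO)cc1OCc1ccccc1 | intermediate
14 | (3R)-1,4-bis[3-(benzyloxy)-4-methoxyphenyl]-3-{[(tert-butyldiphenylsilyl)oxy]methyl}butan-1-one | COc1ccc(C(=O)C[C@@H](Cc2ccc(OC)c(OCc3ccccc3)c2)CO[Si](c2ccccc2)(c2ccccc2)C(C)(C)C)cc1OCc1ccccc1 | intermediate
15 | (1Z,3R)-1,4-bis[3-(benzyloxy)-4-methoxyphenyl]-3-{[(tert-butyldiphenylsilyl)oxy]methyl}-1-[(trimethylsilyl)oxy]but-1-ene | COc1ccc(/C(O[Si](C)(C)C)=C/[C@@H](Cc2ccc(OC)c(OCc3ccccc3)c2)CO[Si](c2ccccc2)(c2ccccc2)C(C)(C)C)cc1OCc1ccccc1 | intermediate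
16 | formaldehyde | C=O | starting material
17 | (2RS,3R)-1,4-bis[3-(benzyloxy)-4-methoxyphenyl]-3-{[(tert-butyldiphenylsilyl)oxy]methyl}-2-(hydroxymethyl)butan-1-one (seco keto alcohol, both C2 epimers) | COc1ccc(C(=O)C(CO)[C@@H](Cc2ccc(OC)c(OCc3ccccc3)c2)CO[Si](c2ccccc2)(c2ccccc2)C(C)(C)C)cc1OCc1ccccc1 | intermediate
18 | (2S,3R,4RS)-4-[3-(benzyloxy)-4-methoxybenzoyl]-2-[3-(benzyloxy)-4-methoxyphenyl]-3-{[(tert-butyldiphenylsilyl)oxy]methyl}oxolane (both C4 epimers) | COc1ccc(C(=O)C2CO[C@H](c3ccc(OC)c(OCc4ccccc4)c3)[C@H]2CO[Si](c3ccccc3)(c3ccccc3)C(C)(C)C)cc1OCc1ccccc1 | intermediate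
19 | (2S,3R,4S)-4-[3-(benzyloxy)-4-methoxybenzoyl]-2-[3-(benzyloxy)-4-methoxyphenyl]-3-{[(tert-butyldiphenylsilyl)oxy]methyl}oxolane | COc1ccc(C(=O)[C@@H]2CO[C@H](c3ccc(OC)c(OCc4ccccc4)c3)[C@H]2CO[Si](c3ccccc3)(c3ccccc3)C(C)(C)C)cc1OCc1ccccc1 | intermediate
20 | (2S,3R,4S)-4-[3-(benzyloxy)-4-methoxybenzoyl]-2-[3-(benzyloxy)-4-methoxyphenyl]-3-(hydroxymethyl)oxolane | COc1ccc(C(=O)[C@@H]2CO[C@H](c3ccc(OC)c(OCc4ccccc4)c3)[C@H]2CO)cc1OCc1ccccc1 | intermediate
21 | (2S,3R,4S)-4-(3-hydroxy-4-methoxybenzoyl)-2-(3-hydroxy-4-methoxyphenyl)-3-(hydroxymethyl)oxolane | COc1ccc(C(=O)[C@@H]2CO[C@H](c3ccc(OC)c(O)c3)[C@H]2CO)cc1O | target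

**Step count**
Total steps: 13. Longest linear sequence: 12 (steps 1–4 and 6–13; step 5 is the side branch).

**Steps most likely to fail**

Step 10. What may go wrong: further oxidation of the product at its C2–H once the substrate runs low, electron transfer from the aroyl ring or a benzyl ether if the potential drifts upward, or closure on both faces of the cation. Fallback: the same C–H bond is broken by hydride abstraction instead of electrolysis. It sets out from 17, which is treated with DDQ (1.3 equiv), 2,6-dichloropyridine and 4 Å molecular sieves in CH2Cl2 at 0 °C to rt. The quinone removes hydride from the benzylic CH2 of the electron-rich ring and the C5 hydroxyl closes the oxolane as before. It comes back to the route at 18; no compound outside the list is made (F0).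

Step 6. What may go wrong: collapse of the lactolate during the addition and a second attack of the aryllithium to give a diaryl carbinol, or enolisation of the lactone by the aryllithium. Fallback: the acyl carbon is first turned into a Weinreb amide, which cannot add twice. It sets out from 8, which is opened with MeNH(OMe)·HCl and AlMe3 in CH2Cl2 at 0 °C to the hydroxy Weinreb amide F1. This is silylated at once (TBDPSCl, imidazole, DMF) to the silyl ether F2, so that it cannot close back to the lactone. Aryllithium 11, made from 10 as in step 6, is then added at −78 °C. It comes back to the route at 14.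

Step 11. What may go wrong: slow or incomplete epimerisation at C4, an equilibrium that keeps a sizeable share of the 3,4-cis isomer, or loss of the silyl group to methoxide. Fallback: C4 is set by substrate control before the oxolane exists. It sets out from 8, whose lithium enolate (LiN(i-Pr)2, THF, −78 °C) is treated with monomeric formaldehyde 16. Attack anti to the benzyl group should give the trans hydroxymethyl lactone F3. TESCl and imidazole give the triethylsilyl ether F4, and aryllithium 11 at −78 °C opens it to the hydroxy ketone F5. TBDPSCl and imidazole give the bis-silyl ether F6, and PPTS in MeOH at 0 °C removes only the triethylsilyl group to give the single 2S epimer of the seco keto alcohol F7. Electrolysis of F7 as in step 10 should give the all-trans oxolane directly, so the route is rejoined at 19 and step 11 is not needed.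

**Further compounds**
F0 | step 10 | none | none
F1 | step 6 | (3R)-4-[3-(benzyloxy)-4-methoxyphenyl]-3-(hydroxymethyl)-N-methoxy-N-methylbutanamide | CON(C)C(=O)C[C@@H](Cc1ccc(OC)c(OCc2ccccc2)c1)CO
F2 | step 6 | (3R)-4-[3-(benzyloxy)-4-methoxyphenyl]-3-{[(tert-butyldiphenylsilyl)oxy]methyl}-N-methoxy-N-methylbutanamide | CON(C)C(=O)C[C@@H](Cc1ccc(OC)c(OCc2ccccc2)c1)CO[Si](c1ccccc1)(c1ccccc1)C(C)(C)C
F3 | step 11 | (3S,4R)-4-[3-(benzyloxy)-4-methoxybenzyl]-3-(hydroxymethyl)oxolan-2-one | O=C1[C@H](CO)[C@@H](Cc2ccc(OC)c(OCc3ccccc3)c2)CO1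
F4 | step 11 | (3S,4R)-4-[3-(benzyloxy)-4-methoxybenzyl]-3-{[(triethylsilyl)oxy]methyl}oxolan-2-one | O=C1[C@H](CO[Si](CC)(CC)CC)[C@@H](Cc2ccc(OC)c(OCc3ccccc3)c2)CO1
F5 | step 11 | (2S,3R)-1,4-bis[3-(benzyloxy)-4-methoxyphenyl]-3-(hydroxymethyl)-2-{[(triethylsilyl)oxy]methyl}butan-1-one | COc1ccc(C(=O)[C@H](CO[Si](CC)(CC)CC)[C@@H](Cc2ccc(OC)c(OCc3ccccc3)c2)CO)cc1OCc1ccccc1
F6 | step 11 | (2S,3R)-1,4-bis[3-(benzyloxy)-4-methoxyphenyl]-3-{[(tert-butyldiphenylsilyl)oxy]methyl}-2-{[(triethylsilyl)oxy]methyl}butan-1-one | COc1ccc(C(=O)[C@H](CO[Si](CC)(CC)CC)[C@@H](Cc2ccc(OC)c(OCc3ccccc3)c2)CO[Si](c2ccccc2)(c2ccccc2)C(C)(C)C)cc1OCc1ccccc1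
F7 | step 11 | (2S,3R)-1,4-bis[3-(benzyloxy)-4-methoxyphenyl]-3-{[(tert-butyldiphenylsilyl)oxy]methyl}-2-(hydroxymethyl)butan-1-one (single 2S epimer of 17) | COc1ccc(C(=O)[C@H](CO)[C@@H](Cc2ccc(OC)c(OCc3ccccc3)c2)CO[Si](c2ccccc2)(c2ccccc2)C(C)(C)C)cc1OCc1ccccc1
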